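The furan ring is formed last. Because the furan (O1′, C2′–C5′) bears only one substituent, at C3′, a terminal alkyne on carbinol carbon C1 can supply C3′–C4′, and either orientation of addition converges on the same product. Heating the (S)-propargylic acetate 23 in 4-phenyloxazole gives a [4+2] adduct across oxazole C2/C5 that loses benzonitrile, creating bonds C2′–C3′ and C4′–C5′ and the aromatic ring in one operation. Precursor 23 is an acyclic C19 keto trienynyl acetate. Its stereocentre comes from (R)-glycidol, its three E-alkenes from geranyl bromide and a methylalumination, and its C14 ketone is carried as a dithiane until the step before.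

Key step: step 15

Remark (numbering): chain atoms are C1 (carbinol) to C17 and furan atoms O1′, C2′–C5′, as in the target name; 23 is numbered from its alkyne carbon.
Remark (configuration): C2 of (R)-glycidol becomes C1 of the target, the epoxide CH2 becomes C2 and the CH2OH carbon becomes C3′; no bond at this carbon is broken, and the CIP ranking then gives S in 16–26. The structures of target, precursor and starting materials were checked on this basis and need no correction.
Remark (precursor design): the β,γ-unsaturated C14 ketone is released from its thioketal only in step 14, under neutral conditions, so it never meets base or organometallic reagents. Commercial geranyl bromide, 1-(trimethylsilyl)propyne and 4-phenyloxazole are assumed.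

Step 1
Reactants: 1 geranyl bromide; 2 1-(trimethylsilyl)propyne
Product: 4 trimethyl[(5E)-6,10-dimethylundeca-5,9-dien-1-yn-1-yl]silane, via lithiated silylpropyne 3 (not isolated)
Conditions: 2, n-BuLi, THF, −20 °C; then 1, −78 → 0 °C
Reagents that add atoms: none
Why: Propargylic alkylation, in which the silyl-capped propargyl anion displaces the primary allylic bromide by SN2 at its CH2 terminus and extends the chain by three carbons without touching the 2E alkene.

Step 2
Reactants: 4 trimethyl[(5E)-6,10-dimethylundeca-5,9-dien-1-yn-1-yl]silane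
Product: 5 (2E,6E)-2,6-dimethyl-11-(trimethylsilyl)undeca-2,6-dien-10-yn-1-ol
Conditions: SeO2 (0.2 equiv), t-BuOOH, salicylic acid (cat.), CH2Cl2, 0 °C → rt
Reagents that add atoms: tert-butyl hydroperoxide, CC(C)(C)OO (oxygen relayed by SeO2, O=[Se]=O)
Why: Riley allylic oxidation (ene reaction, then [2,3]-sigmatropic shift) should attack the E-methyl group of the terminal isopropylidene unit in preference to the more hindered internal alkene, giving the E-allylic alcohol that becomes C11=C12–C13.

Step 3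
Reactants: 5 (2E,6E)-2,6-dimethyl-11-(trimethylsilyl)undeca-2,6-dien-10-yn-1-ol
Product: 6 [(5E,9E)-11-bromo-6,10-dimethylundeca-5,9-dien-1-yn-1-yl]trimethylsilane
Conditions: CBr4, PPh3, CH2Cl2, −20 → 0 °C
Reagents that add atoms: carbon tetrabromide, BrC(Br)(Br)Br
Why: Appel reaction, in which bromide displaces the primary alkoxyphosphonium ion by SN2 under neutral conditions, so the allylic bromide keeps its E geometry.

Step 4
Reactants: 7 isovaleraldehyde
Product: 8 2-(2-methylpropyl)-1,3-dithiane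
Conditions: HS(CH2)3SH, BF3·OEt2 (cat.), CH2Cl2, 0 °C → rt
Reagents that add atoms: propane-1,3-dithiol, SCCCS
Why: Lewis acid-catalysed thioacetalisation turns the aldehyde carbon (future C14) into an acyl-anion equivalent.

Step 5
Reactants: 8 2-(2-methylpropyl)-1,3-dithiane; 6 [(5E,9E)-11-bromo-6,10-dimethylundeca-5,9-dien-1-yn-1-yl]trimethylsilane
Product: 10 trimethyl{(5E,9E)-6,10-dimethyl-11-[2-(2-methylpropyl)-1,3-dithian-2-yl]undeca-5,9-dien-1-yn-1-yl}silane, via lithiated dithiane 9 (not isolated)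
Conditions: 8, n-BuLi, THF, −30 °C; then 6, −78 → −20 °C
Reagents that add atoms: none
Why: Corey–Seebach alkylation, in which the 2-lithio-1,3-dithiane attacks the primary allylic bromide by SN2 to form C13–C14 with the ketone masked as a base-stable thioketal, the silyl cap sparing the alkyne from deprotonation.

Step 6
Reactants: 10 trimethyl{(5E,9E)-6,10-dimethyl-11-[2-(2-methylpropyl)-1,3-dithian-2-yl]undeca-5,9-dien-1-yn-1-yl}silane
Product: 11 2-[(2E,6E)-2,6-dimethylundeca-2,6-dien-10-yn-1-yl]-2-(2-methylpropyl)-1,3-dithiane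
Conditions: K2CO3 (0.2 equiv), MeOH–THF, rt
Reagents that add atoms: none
Why: Methoxide-mediated protodesilylation cleaves only the C(sp)–Si bond and frees the terminal alkyne needed for carbometalation.

Step 7
Reactants: 12 (R)-glycidol
Product: 13 triethyl{[(2S)-oxiran-2-yl]methoxy}silane
Conditions: Et3SiCl, imidazole, CH2Cl2, 0 °C
Reagents that add atoms: chlorotriethylsilane, CC[Si](Cl)(CC)CC
Why: O-Silylation of the primary alcohol leaves the epoxide and its stereocentre untouched; the descriptor changes from R to S only because the CIP ranking changes.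

Step 8
Reactants: 11 2-[(2E,6E)-2,6-dimethylundeca-2,6-dien-10-yn-1-yl]-2-(2-methylpropyl)-1,3-dithiane; 13 triethyl{[(2S)-oxiran-2-yl]methoxy}silane
Product: 16 (2S,4E,8E,12E)-5,9,13-trimethyl-14-[2-(2-methylpropyl)-1,3-dithian-2-yl]-1-[(triethylsilyl)oxy]tetradeca-4,8,12-trien-2-ol, via alkenylalane 14 (not isolated), via lithium alanate 15 (not isolated)
Conditions: 11, Me3Al (2 equiv), Cp2ZrCl2 (0.25 equiv), (CH2Cl)2, rt; volatiles removed; n-BuLi, hexane–THF, −30 °C; then 13, 0 °C → rt; aq. KNaC4H4O6 (potassium sodium tartrate)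
Reagents that add atoms: trimethylaluminium, C[Al](C)C
Why: Zirconium-catalysed (Negishi) carboalumination adds methyl and aluminium syn across the terminal alkyne with aluminium on the terminal carbon, which fixes the E geometry of the new trisubstituted alkene (target C3=C4), and the derived alanate opens the epoxide by SN2 at its unsubstituted carbon, so the glycidol stereocentre is not touched and appears as the 2S carbinol.

Step 9
Reactants: 16 (2S,4E,8E,12E)-5,9,13-trimethyl-14-[2-(2-methylpropyl)-1,3-dithian-2-yl]-1-[(triethylsilyl)oxy]tetradeca-4,8,12-trien-2-ol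
Product: 17 (2S,4E,8E,12E)-2-[(tert-butyldimethylsilyl)oxy]-5,9,13-trimethyl-14-[2-(2-methylpropyl)-1,3-dithian-2-yl]-1-[(triethylsilyl)oxy]tetradeca-4,8,12-triene
Conditions: t-BuMe2SiCl, imidazole, DMF, rt
Reagents that add atoms: tert-butylchlorodimethylsilane, CC(C)(C)[Si](C)(C)Cl
Why: Standard silylation of the secondary alcohol gives a robust ether that differs clearly in lability from the primary triethylsilyl ether.

Step 10
Reactants: 17 (2S,4E,8E,12E)-2-[(tert-butyldimethylsilyl)oxy]-5,9,13-trimethyl-14-[2-(2-methylpropyl)-1,3-dithian-2-yl]-1-[(triethylsilyl)oxy]tetradeca-4,8,12-triene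
Product: 19 (2S,4E,8E,12E)-2-[(tert-butyldimethylsilyl)oxy]-5,9,13-trimethyl-14-[2-(2-methylpropyl)-1,3-dithian-2-yl]tetradeca-4,8,12-trienal, via alkoxysulfonium salt 18 (not isolated)
Conditions: (COCl)2, DMSO, CH2Cl2, −78 °C; 17, −78 → −40 °C; i-Pr2NEt, −78 → 0 °C
Reagents that add atoms: none
Why: Swern oxidation applied directly to a primary triethylsilyl ether, in which chlorodimethylsulfonium chloride cleaves the unhindered primary O–Si bond to give the alkoxysulfonium salt and the amine converts this into the aldehyde, while the secondary silyl ether, the thioketal and the alkenes are left alone and the low temperature protects the α-stereocentre.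

Step 11
Reactants: 19 (2S,4E,8E,12E)-2-[(tert-butyldimethylsilyl)oxy]-5,9,13-trimethyl-14-[2-(2-methylpropyl)-1,3-dithian-2-yl]tetradeca-4,8,12-trienal
Product: 20 (3S,5E,9E,13E)-3-[(tert-butyldimethylsilyl)oxy]-6,10,14-trimethyl-15-[2-(2-methylpropyl)-1,3-dithian-2-yl]pentadeca-5,9,13-trien-1-yne
Conditions: dimethyl (1-diazo-2-oxopropyl)phosphonate, K2CO3, MeOH, 0 °C → rt (19 used crude)
Reagents that add atoms: dimethyl (1-diazo-2-oxopropyl)phosphonate, CC(=O)C(=[N+]=[N-])P(=O)(OC)OC
Why: Seyferth–Gilbert homologation in the Ohira–Bestmann form, in which the diazomethylphosphonate anion released by methanolysis olefinates the aldehyde and the diazoalkene loses N2 to give the terminal alkyne by 1,2-hydrogen shift, under conditions mild enough for an α-silyloxy aldehyde to keep its configuration.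

Step 12
Reactants: 20 (3S,5E,9E,13E)-3-[(tert-butyldimethylsilyl)oxy]-6,10,14-trimethyl-15-[2-(2-methylpropyl)-1,3-dithian-2-yl]pentadeca-5,9,13-trien-1-yne
Product: 21 (3S,5E,9E,13E)-6,10,14-trimethyl-15-[2-(2-methylpropyl)-1,3-dithian-2-yl]pentadeca-5,9,13-trien-1-yn-3-ol
Conditions: Bu4NF, THF, 0 °C
Reagents that add atoms: none
Why: Fluoride-induced cleavage of the silyl ether releases the propargylic alcohol without touching the C–O bond, so C3 stays S.

Step 13
Reactants: 21 (3S,5E,9E,13E)-6,10,14-trimethyl-15-[2-(2-methylpropyl)-1,3-dithian-2-yl]pentadeca-5,9,13-trien-1-yn-3-ol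
Product: 22 (3S,5E,9E,13E)-6,10,14-trimethyl-15-[2-(2-methylpropyl)-1,3-dithian-2-yl]pentadeca-5,9,13-trien-1-yn-3-yl acetate
Conditions: Ac2O, DMAP (cat.), pyridine, 0 °C → rt
Reagents that add atoms: acetic anhydride, CC(=O)OC(C)=O
Why: DMAP-catalysed O-acylation of the secondary alcohol proceeds with retention because only the O–H bond reacts.

Step 14
Reactants: 22 (3S,5E,9E,13E)-6,10,14-trimethyl-15-[2-(2-methylpropyl)-1,3-dithian-2-yl]pentadeca-5,9,13-trien-1-yn-3-yl acetate
Product: 23 (3S,5E,9E,13E)-6,10,14,18-tetramethyl-16-oxononadeca-5,9,13-trien-1-yn-3-yl acetate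
Conditions: MeI (excess), CaCO3, MeCN–H2O (9:1), 40 °C, dark
Reagents that add atoms: water, O
Why: Alkylative thioketal hydrolysis, in which S-methylation makes sulfur a leaving group and water captures the thionium ion, while CaCO3 keeps the medium neutral so that the acetate survives and the new β,γ-unsaturated ketone is not drawn into conjugation.

Step 15
Reactants: 23 (3S,5E,9E,13E)-6,10,14,18-tetramethyl-16-oxononadeca-5,9,13-trien-1-yn-3-yl acetate; 24 4-phenyloxazole
Product: 26 (1S,3E,7E,11E)-1-(furan-3-yl)-4,8,12,16-tetramethyl-14-oxoheptadeca-3,7,11-trien-1-yl acetate, via bicyclic cycloadduct 25 (not isolated)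
Conditions: 24 (8 equiv, neat), BHT (cat.), base-washed sealed tube, Ar, 175–185 °C; then 24 and PhCN removed by bulb-to-bulb distillation
Reagents that add atoms: none
Why: The oxazole acts as a 2-azadiene through C2 and C5 and the terminal alkyne of 23 as the 2π partner in a thermal, concerted [4+2] cycloaddition that gives the 7-oxa-2-azabicyclo[2.2.1]hepta-2,5-diene 25, which at once undergoes a retro-[4+2] that expels N3≡C4–Ph as benzonitrile and leaves O1′, C2′ and C5′ (from the oxazole) joined to C3′ and C4′ (from the alkyne). The closest known reaction type is the oxazole–alkyne Diels–Alder/retro-Diels–Alder furan synthesis, established for 4-phenyloxazole with unactivated and propargylically oxygenated alkynes. The furan ring is closed by cycloaddition at two C–C bonds (C2′–C3′ and C4′–C5′) followed by cycloreversion, and the gain in aromaticity together with the stable nitrile makes the sequence irreversible. No stereocentre is created; C1 is a spectator whose C–O bond is never broken, so the S configuration set in step 8 is carried through. Only chemoselectivity is required: regiochemistry is irrelevant because both orientations give the same 3-monosubstituted furan, the three trisubstituted alkenes are too hindered and electron-rich to compete as 2π partners, and neat excess oxazole at the lowest temperature that sustains reaction should make the bimolecular cycloaddition faster than [3,3] shifts of the 1,5-enyne or of the propargylic acetate and than conjugation of the β,γ-enone.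

Compound list
1 | geranyl bromide, (2E)-1-bromo-3,7-dimethylocta-2,6-diene | CC(C)=CCC/C(C)=C/CBr | starting material
2 | 1-(trimethylsilyl)propyne, trimethyl(prop-1-yn-1-yl)silane | CC#C[Si](C)(C)C | starting material
3 | [3-(trimethylsilyl)prop-2-yn-1-yl]lithium | [Li]CC#C[Si](C)(C)C | intermediate (not isolated)
4 | trimethyl[(5E)-6,10-dimethylundeca-5,9-dien-1-yn-1-yl]silane | CC(C)=CCC/C(C)=C/CCC#C[Si](C)(C)C | intermediate
5 | (2E,6E)-2,6-dimethyl-11-(trimethylsilyl)undeca-2,6-dien-10-yn-1-ol | OC/C(C)=C/CC/C(C)=C/CCC#C[Si](C)(C)C | intermediate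
6 | [(5E,9E)-11-bromo-6,10-dimethylundeca-5,9-dien-1-yn-1-yl]trimethylsilane | BrC/C(C)=C/CC/C(C)=C/CCC#C[Si](C)(C)C | intermediate
7 | isovaleraldehyde, 3-methylbutanal | CC(C)CC=O | starting material
8 | 2-(2-methylpropyl)-1,3-dithiane | CC(C)CC1SCCCS1 | intermediate
9 | [2-(2-methylpropyl)-1,3-dithian-2-yl]lithium | [Li]C1(CC(C)C)SCCCS1 | intermediate (not isolated)
10 | trimethyl{(5E,9E)-6,10-dimethyl-11-[2-(2-methylpropyl)-1,3-dithian-2-yl]undeca-5,9-dien-1-yn-1-yl}silane | CC(C)CC1(C/C(C)=C/CC/C(C)=C/CCC#C[Si](C)(C)C)SCCCS1 | intermediate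
11 | 2-[(2E,6E)-2,6-dimethylundeca-2,6-dien-10-yn-1-yl]-2-(2-methylpropyl)-1,3-dithiane | CC(C)CC1(C/C(C)=C/CC/C(C)=C/CCC#C)SCCCS1 | intermediate
12 | (R)-glycidol, [(2R)-oxiran-2-yl]methanol | C1[C@H](O1)CO | starting material
13 | triethyl{[(2S)-oxiran-2-yl]methoxy}silane | C1[C@H](O1)CO[Si](CC)(CC)CC | intermediate
14 | dimethyl{(1E,5E,9E)-2,6,10-trimethyl-11-[2-(2-methylpropyl)-1,3-dithian-2-yl]undeca-1,5,9-trien-1-yl}alumane | CC(C)CC1(C/C(C)=C/CC/C(C)=C/CC/C(C)=C/[Al](C)C)SCCCS1 | intermediate (not isolated)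
15 | lithium butyl(dimethyl){(1E,5E,9E)-2,6,10-trimethyl-11-[2-(2-methylpropyl)-1,3-dithian-2-yl]undeca-1,5,9-trien-1-yl}aluminate | CC(C)CC1(C/C(C)=C/CC/C(C)=C/CC/C(C)=C/[Al-](C)(C)CCCC)SCCCS1.[Li+] | intermediate (not isolated)
16 | (2S,4E,8E,12E)-5,9,13-trimethyl-14-[2-(2-methylpropyl)-1,3-dithian-2-yl]-1-[(triethylsilyl)oxy]tetradeca-4,8,12-trien-2-ol | O[C@@H](C/C=C(\C)CC/C=C(\C)CC/C=C(\C)CC1(CC(C)C)SCCCS1)CO[Si](CC)(CC)CC | intermediate
17 | (2S,4E,8E,12E)-2-[(tert-butyldimethylsilyl)oxy]-5,9,13-trimethyl-14-[2-(2-methylpropyl)-1,3-dithian-2-yl]-1-[(triethylsilyl)oxy]tetradeca-4,8,12-triene | CC(C)(C)[Si](C)(C)O[C@@H](C/C=C(\C)CC/C=C(\C)CC/C=C(\C)CC1(CC(C)C)SCCCS1)CO[Si](CC)(CC)CC | intermediate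
18 | {[(2S,4E,8E,12E)-2-[(tert-butyldimethylsilyl)oxy]-5,9,13-trimethyl-14-[2-(2-methylpropyl)-1,3-dithian-2-yl]tetradeca-4,8,12-trien-1-yl]oxy}dimethylsulfonium chloride | CC(C)(C)[Si](C)(C)O[C@@H](C/C=C(\C)CC/C=C(\C)CC/C=C(\C)CC1(CC(C)C)SCCCS1)CO[S+](C)C.[Cl-] | intermediate (not isolated)
19 | (2S,4E,8E,12E)-2-[(tert-butyldimethylsilyl)oxy]-5,9,13-trimethyl-14-[2-(2-methylpropyl)-1,3-dithian-2-yl]tetradeca-4,8,12-trienal | CC(C)(C)[Si](C)(C)O[C@@H](C/C=C(\C)CC/C=C(\C)CC/C=C(\C)CC1(CC(C)C)SCCCS1)C=O | intermediate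
20 | (3S,5E,9E,13E)-3-[(tert-butyldimethylsilyl)oxy]-6,10,14-trimethyl-15-[2-(2-methylpropyl)-1,3-dithian-2-yl]pentadeca-5,9,13-trien-1-yne | CC(C)(C)[Si](C)(C)O[C@@H](C/C=C(\C)CC/C=C(\C)CC/C=C(\C)CC1(CC(C)C)SCCCS1)C#C | intermediate
21 | (3S,5E,9E,13E)-6,10,14-trimethyl-15-[2-(2-methylpropyl)-1,3-dithian-2-yl]pentadeca-5,9,13-trien-1-yn-3-ol | O[C@@H](C/C=C(\C)CC/C=C(\C)CC/C=C(\C)CC1(CC(C)C)SCCCS1)C#C | intermediate
22 | (3S,5E,9E,13E)-6,10,14-trimethyl-15-[2-(2-methylpropyl)-1,3-dithian-2-yl]pentadeca-5,9,13-trien-1-yn-3-yl acetate | CC(=O)O[C@@H](C/C=C(\C)CC/C=C(\C)CC/C=C(\C)CC1(CC(C)C)SCCCS1)C#C | intermediate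
23 | (3S,5E,9E,13E)-6,10,14,18-tetramethyl-16-oxononadeca-5,9,13-trien-1-yn-3-yl acetate | CC(=O)O[C@@H](C/C=C(\C)CC/C=C(\C)CC/C=C(\C)CC(=O)CC(C)C)C#C | intermediate (key-step precursor)
24 | 4-phenyloxazole | c1ccc(cc1)-c1cocn1 | starting material
25 | (1S,3E,7E,11E)-4,8,12,16-tetramethyl-14-oxo-1-(3-phenyl-7-oxa-2-azabicyclo[2.2.1]hepta-2,5-dien-6-yl)heptadeca-3,7,11-trien-1-yl acetate (6-yl orientation drawn; the 5-yl orientation gives the same furan; bridgehead configuration unassigned) | CC(=O)O[C@@H](C/C=C(\C)CC/C=C(\C)CC/C=C(\C)CC(=O)CC(C)C)C1=CC2OC1N=C2c1ccccc1 | intermediate (not isolated)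
26 | (1S,3E,7E,11E)-1-(furan-3-yl)-4,8,12,16-tetramethyl-14-oxoheptadeca-3,7,11-trien-1-yl acetate | CC(=O)O[C@@H](C/C=C(\C)CC/C=C(\C)CC/C=C(\C)CC(=O)CC(C)C)c1ccoc1 | target

Total step count: 15.
Longest linear sequence: 13 steps (steps 1–3, 5, 6 and 8–15); steps 4 and 7 prepare side fragments.

Steps most likely to fail

Step 15. The intermolecular cycloaddition may be outrun by unimolecular thermal change of 23: a [3,3] shift of the 1,5-enyne or of the propargylic acetate, loss of acetic acid, or migration of the C11=C12 bond into conjugation. The fallback brings the furan in preformed. Setting out from alkyne 11, the alanate 15 made as in step 8 would be quenched with oxirane to give (3E,7E,11E)-4,8,12-trimethyl-13-[2-(2-methylpropyl)-1,3-dithian-2-yl]trideca-3,7,11-trien-1-ol F1. Parikh–Doering oxidation (SO3·pyridine, DMSO, i-Pr2NEt, 0 °C) would give (3E,7E,11E)-4,8,12-trimethyl-13-[2-(2-methylpropyl)-1,3-dithian-2-yl]trideca-3,7,11-trienal F2, to be used at once. Addition of furan-3-yllithium F3 (from 3-bromofuran and n-BuLi, THF, −78 °C) would give racemic (3E,7E,11E)-1-(furan-3-yl)-4,8,12-trimethyl-13-[2-(2-methylpropyl)-1,3-dithian-2-yl]trideca-3,7,11-trien-1-ol F4. MnO2 in CH2Cl2 would oxidise it to (3E,7E,11E)-1-(furan-3-yl)-4,8,12-trimethyl-13-[2-(2-methylpropyl)-1,3-dithian-2-yl]trideca-3,7,11-trien-1-one F5. Corey–Bakshi–Shibata reduction with the (R)-2-methyl-oxazaborolidine and catecholborane at −78 °C, the furyl ring acting as the large group, should deliver (1S,3E,7E,11E)-1-(furan-3-yl)-4,8,12-trimethyl-13-[2-(2-methylpropyl)-1,3-dithian-2-yl]trideca-3,7,11-trien-1-ol F6. Acetylation as in step 13 would give (1S,3E,7E,11E)-1-(furan-3-yl)-4,8,12-trimethyl-13-[2-(2-methylpropyl)-1,3-dithian-2-yl]trideca-3,7,11-trien-1-yl acetate F7, and methyl iodide with CaCO3 as in step 14 would release the ketone and arrive at 26.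

Step 8. Transfer of the alkenyl group from the alanate to the epoxide may be slow, so that methyl or butyl transfer or loss of the silyl group competes. The fallback uses an alkenyllithium instead. From 11, the alkenylalane 14 generated as in step 8 would be quenched with I2 (THF, −30 °C) to give 2-[(2E,6E,10E)-11-iodo-2,6,10-trimethylundeca-2,6,10-trien-1-yl]-2-(2-methylpropyl)-1,3-dithiane F8. Iodine–lithium exchange (t-BuLi, Et2O, −78 °C) would give {(1E,5E,9E)-2,6,10-trimethyl-11-[2-(2-methylpropyl)-1,3-dithian-2-yl]undeca-1,5,9-trien-1-yl}lithium F9. With epoxide 13 and BF3·OEt2 at −78 °C this should open the oxirane at its CH2 terminus and rejoin the route at 16.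

Step 10. The excess chlorosulfonium reagent needed to cleave the Si–O bond may attack the thioketal sulfur atoms, or the aldehyde may epimerise while the mixture is warmed. The fallback separates deprotection from oxidation. From 17, acid-catalysed methanolysis (pyridinium p-toluenesulfonate, MeOH–CH2Cl2, 0 °C) would remove only the primary triethylsilyl group to give (2S,4E,8E,12E)-2-[(tert-butyldimethylsilyl)oxy]-5,9,13-trimethyl-14-[2-(2-methylpropyl)-1,3-dithian-2-yl]tetradeca-4,8,12-trien-1-ol F10. A Parikh–Doering oxidation (SO3·pyridine, DMSO, i-Pr2NEt, 0 °C), which involves no chlorinating species, would then give 19.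

Further compounds
F1 | step 15 | (3E,7E,11E)-4,8,12-trimethyl-13-[2-(2-methylpropyl)-1,3-dithian-2-yl]trideca-3,7,11-trien-1-ol | OCC/C=C(\C)CC/C=C(\C)CC/C=C(\C)CC1(CC(C)C)SCCCS1
F2 | step 15 | (3E,7E,11E)-4,8,12-trimethyl-13-[2-(2-methylpropyl)-1,3-dithian-2-yl]trideca-3,7,11-trienal | O=CC/C=C(\C)CC/C=C(\C)CC/C=C(\C)CC1(CC(C)C)SCCCS1
F3 | step 15 | furan-3-yllithium | [Li]c1ccoc1
F4 | step 15 | (3E,7E,11E)-1-(furan-3-yl)-4,8,12-trimethyl-13-[2-(2-methylpropyl)-1,3-dithian-2-yl]trideca-3,7,11-trien-1-ol (racemic) | OC(C/C=C(\C)CC/C=C(\C)CC/C=C(\C)CC1(CC(C)C)SCCCS1)c1ccoc1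
F5 | step 15 | (3E,7E,11E)-1-(furan-3-yl)-4,8,12-trimethyl-13-[2-(2-methylpropyl)-1,3-dithian-2-yl]trideca-3,7,11-trien-1-one | O=C(C/C=C(\C)CC/C=C(\C)CC/C=C(\C)CC1(CC(C)C)SCCCS1)c1ccoc1
F6 | step 15 | (1S,3E,7E,11E)-1-(furan-3-yl)-4,8,12-trimethyl-13-[2-(2-methylpropyl)-1,3-dithian-2-yl]trideca-3,7,11-trien-1-ol | O[C@@H](C/C=C(\C)CC/C=C(\C)CC/C=C(\C)CC1(CC(C)C)SCCCS1)c1ccoc1
F7 | step 15 | (1S,3E,7E,11E)-1-(furan-3-yl)-4,8,12-trimethyl-13-[2-(2-methylpropyl)-1,3-dithian-2-yl]trideca-3,7,11-trien-1-yl acetate | CC(=O)O[C@@H](C/C=C(\C)CC/C=C(\C)CC/C=C(\C)CC1(CC(C)C)SCCCS1)c1ccoc1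
F8 | step 8 | 2-[(2E,6E,10E)-11-iodo-2,6,10-trimethylundeca-2,6,10-trien-1-yl]-2-(2-methylpropyl)-1,3-dithiane | CC(C)CC1(C/C(C)=C/CC/C(C)=C/CC/C(C)=C/I)SCCCS1
F9 | step 8 | {(1E,5E,9E)-2,6,10-trimethyl-11-[2-(2-methylpropyl)-1,3-dithian-2-yl]undeca-1,5,9-trien-1-yl}lithium | CC(C)CC1(C/C(C)=C/CC/C(C)=C/CC/C(C)=C/[Li])SCCCS1
F10 | step 10 | (2S,4E,8E,12E)-2-[(tert-butyldimethylsilyl)oxy]-5,9,13-trimethyl-14-[2-(2-methylpropyl)-1,3-dithian-2-yl]tetradeca-4,8,12-trien-1-ol | CC(C)(C)[Si](C)(C)O[C@@H](C/C=C(\C)CC/C=C(\C)CC/C=C(\C)CC1(CC(C)C)SCCCS1)CO
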